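**Anal**ysis and route for 5,7-dihydroxy-8-[(1R)-1-(4-hydroxyphenyl)ethyl]-3-methoxy-2-(4-methoxyphenyl)-4H-chromen-4-one (16)

## Analysis of the target

Target 16 is a 3-methoxyflavone. Its benzo ring A carries hydroxyls at C5 and C7 and a 1-(4-hydroxyphenyl)ethyl group at C8; its pyranone ring C carries a methoxy group at C3 and the 4-methoxyphenyl ring B at C2. The aryl ring of the side chain is called ring D here. The only stereocentre is the side-chain methine, which is R (priorities: ring A carbon C8 > ring D > CH3 > H). It has no neighbouring stereo-element, so it has to be set by a catalyst. This centre is doubly benzylic and sits on a phloroglucinol-type ring, so acid can ionise it, with racemisation or loss of the whole side chain by ipso-protonation. A 5-hydroxy-8-substituted flavone can also open and reclose under strong acid to the 6-substituted isomer (Wessely–Moser rearrangement). Two oxygens (O3 and O4') are methyl ethers while three are free phenols, so the phenols need a mask that comes off without acid and without touching methyl ethers. The central regiochemical problem is that C4a is flanked by two oxygen-bearing carbons, C5 and C8a, and whichever oxygen closes ring C decides whether the side chain ends at C8 or at C6. The strategy rests on marking these positions differently in a phenol precursor: iodine on the carbon that becomes C4a, a free hydroxyl on the carbon that becomes C8a (next to C8), and a benzyl ether on the C5 oxygen.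

## Retrosynthetic reasoning

**16 ← 15.** The last cuts are the three O–benzyl bonds at O5, O7 and the ring D oxygen. Benzyl is chosen because hydrogenolysis is neutral and leaves the two methyl ethers, the pyranone and the benzylic C–C bonds alone. No acid ever meets the free 5-hydroxy-8-alkyl flavone.

**15 ← 14.** The O3–CH3 bond is cut. In 14 the 3-hydroxyl is the only free hydroxyl, so the methylation needs no selectivity.

**14 ← 11.** The C3–O bond is cut. C3–H of flavone 11 is the only sp2 C–H next to the carbonyl, so it can be metalated and oxidised through boron. Taking the oxygen out of the ring-forming step lets ring C be built from a simple terminal alkyne.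

**11 ← 6 + 7 + 8.** This is the key disconnection. It cuts C4a–C4, C4–C3 and O1–C2 and opens ring C. Iodophenol 6 carries the iodine on the future C4a and the only free hydroxyl on the future C8a; carbon monoxide 8 becomes C4; alkyne 7 supplies C3, C2 and ring B. Cutting here, and not at the ring A–side chain bond, means the stereocentre is already in place on a simple phenol and the flavone regiochemistry is decided by where the iodine sits. The forward reaction has to carbonylate before it couples, close six-membered and stay basic.

**6 ← 5.** The C–I bond is cut. Phenol 5 has two free ring positions; the forward iodination must take the one ortho to the hydroxyl. The free hydroxyl serves three times: it directs the hydrogenation, it biases the iodination, and it is the ring-closing nucleophile. No protecting-group step is therefore needed between 4 and 11.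

**5 ← 4.** The two new C–H bonds are removed to give 1,1-diarylethene 4. The alkene is terminal and has a hydroxyl ortho to it that can bind a metal, so a chiral catalyst can be anchored next to the prochiral carbon. The stereocentre is thus made late, from an achiral, easily made precursor.

**4 ← 1 + 2 (through 3).** The bond between the carbinol carbon and ring D is cut, then the alkene is traced to tertiary carbinol 3. Ketone 1 already holds the full oxygen pattern of ring A with exactly one free hydroxyl, and Grignard reagent 2 brings ring D. Dehydration of 3 can only go toward the methyl group.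

## Alternatives that were turned down

**Alternative 1: aryne capture of a methyl ketone.**
- Disconnection: the C8–Cα and C8a–O bonds of the styrenyl phenol, leading to aryne A2 (released from silyl triflate A1) and ketone A3.
- Forward key step: fluoride releases A2. The carbonyl oxygen of A3 adds to the aryne carbon remote from the benzyloxy group, and the aryl anion next to that group closes on the carbonyl carbon. The benzoxete opens to an ortho-quinone methide, which tautomerises to A4. A4 is the same compound as 4.
- For: the regiochemistry follows from the inductive effect of the alkoxy group on the aryne, and no excess organometallic is added to a crowded ketone. On this one point it is stronger than step 1 of the chosen route.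
- Against: A1 needs several steps (ortho-silylation, triflation) from a phenol. A3 has α-hydrogens, so enolate chemistry with the aryne competes with carbonyl insertion. The ortho-quinone methide can be trapped by a second aryne instead of tautomerising.
- Comparison: it only delivers 4, which the chosen route reaches in one step from catalogue compounds, and it contributes nothing to the stereocentre or ring C. The chosen strategy buys ring A ready-made and places its risk on ring C, where the C8/C6 question is settled.

**Alternative 2: benzannulation that builds ring A around the stereocentre.**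
- Disconnection: ring A itself, at C8a–C8, C7–C6 and C4a–C8a.
- Forward key step: cyclobutenone A5 opens on heating to a vinylketene, adds to siloxyalkyne A6 in a [2+2] sense, and the new cyclobutenone opens, closes by 6π electrocyclisation and tautomerises to phenol A7.
- For: the three ring A oxygens emerge fully differentiated (free hydroxyl, silyl ether, ethyl ether) with the substituent position fixed by mechanism. The bulky silyl ether would shield the competing position in a later iodination; on this point it is stronger than step 3 of the chosen route, which relies on a steric preference.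
- Against: A6 must be made from a chiral 2-arylpropanoic acid derivative by ynolate homologation under strong base, and that benzylic, carbonyl-activated then propargylic C–H is prone to epimerisation. The ethyl ether ends on O5 and would later have to be cleaved by a Lewis acid beside the 3-methoxy group and the acid-labile benzylic centre. The sequence is clearly longer.
- Comparison: the chosen strategy starts from a commercial ring A, creates the stereocentre late by catalysis on a stable alkene, and ends with neutral hydrogenolysis.

**Alternative 3: ethylene as the CH–CH3 unit by 1,1-diarylation.**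
- Disconnection: both aryl–Cα bonds at once.
- Forward key step: a zerovalent palladium catalyst with a chiral ligand takes up diazonium salt A8, inserts ethylene A9, walks to the benzylic position, transmetalates with boronic acid A10 and reductively eliminates to A11.
- For: it is the most convergent plan; two C–C bonds and the stereocentre form in one step from simple pieces. A11 is the methoxymethyl ether of 5 and is ready for directed metalation. On bond economy it is stronger than the chosen route.
- Against: enantiocontrol for ethylene with two similar electron-rich aryl groups is not established. A10 is a 2,6-dioxygenated boronic acid, which protodeboronates easily and transmetalates slowly. Heck-type and 1,2-diarylation products compete. The methoxymethyl group would later need acid for removal.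
- Comparison: the chosen strategy sets the stereocentre by a hydrogenation in which the substrate's own hydroxyl binds the catalyst, and it keeps that hydroxyl free for iodination and ring closure.

Key step: step 4

Assumption: ketone 1 and Grignard solution 2 are taken as catalogue items; in step 2 the ligand enantiomer that leads to the R centre is fixed by a test hydrogenation, both enantiomers being available.

## Route

Step 1
Reactants: 1 1-[2,4-bis(benzyloxy)-6-hydroxyphenyl]ethan-1-one; 2 [4-(benzyloxy)phenyl]magnesium bromide
Product: 4 3,5-bis(benzyloxy)-2-{1-[4-(benzyloxy)phenyl]ethenyl}phenol, via tertiary carbinol 3 (not isolated)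
Conditions: 2 (3.5 equiv), THF, 0 → 45 °C; aq NH4Cl; crude 3, p-TsOH·H2O (5 mol%), toluene, 40 °C
Reagents that add atoms: none
Why: Grignard addition to an ortho-hydroxyaryl ketone followed by E1 dehydration; the first equivalent of 2 forms the magnesium phenoxide, whose chelate holds and activates the acetyl group for aryl transfer. Carbinol 3 is tertiary and doubly benzylic, so trace acid should dehydrate it, and the alkene can only form toward the methyl group.

Step 2
Reactants: 4 3,5-bis(benzyloxy)-2-{1-[4-(benzyloxy)phenyl]ethenyl}phenol
Product: 5 3,5-bis(benzyloxy)-2-[(1R)-1-(4-benzyloxyphenyl)ethyl]phenol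
Conditions: [Rh(nbd)2]BF4 (2 mol%), the Josiphos ligand 1-[2-(diphenylphosphino)ferrocenyl]ethyldi-tert-butylphosphine (2.2 mol%, enantiomer chosen for the required R centre of 5), Et3N (0.2 equiv), H2 (20 bar), MeOH–THF, 30 °C
Reagents that add atoms: none
Why: Hydroxyl-directed asymmetric hydrogenation of a 1,1-diarylethene; the phenoxide formed with Et3N binds the cationic rhodium–bisphosphine fragment, the alkene is held in a chelate, and the chiral ligand selects the alkene face that receives both hydrogens, which sets the R centre. Homogeneous rhodium should leave the benzyl ethers untouched.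

Step 3
Reactants: 5 3,5-bis(benzyloxy)-2-[(1R)-1-(4-benzyloxyphenyl)ethyl]phenol
Product: 6 3,5-bis(benzyloxy)-2-[(1R)-1-(4-benzyloxyphenyl)ethyl]-6-iodophenol
Conditions: NIS (1.0 equiv), CH2Cl2, −40 → 0 °C, dark
Reagents that add atoms: N-iodosuccinimide, O=C1CCC(=O)N1I
Why: Electrophilic aromatic iodination of a phenol; C6 (ortho to OH) and C4 (para to OH) are electronically alike, but C4 lies between two benzyloxy groups, one of which is pushed toward it by the C2 side chain, whereas C6 has only the small hydroxyl and one freely rotating benzyloxy neighbour, and NIS can be guided by hydrogen bonding to the OH. One equivalent at low temperature should limit di-iodination, and ring D is far less activated; the neutral medium does not endanger the stereocentre.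

Step 4
Reactants: 6 3,5-bis(benzyloxy)-2-[(1R)-1-(4-benzyloxyphenyl)ethyl]-6-iodophenol; 7 4-ethynylanisole; 8 carbon monoxide
Product: 11 5,7-bis(benzyloxy)-8-[(1R)-1-(4-benzyloxyphenyl)ethyl]-2-(4-methoxyphenyl)-4H-chromen-4-one, via ynone 9 (not isolated), via enaminone 10 (not isolated)
Conditions: PdCl2(PPh3)2 (5 mol%), 8 (20 bar), 7 (1.5 equiv), Et2NH, 100 °C, autoclave
Reagents that add atoms: none
Why: The divalent precatalyst is reduced in situ to zerovalent palladium, which inserts into the C–I bond of 6; carbon monoxide insertion gives the aroylpalladium iodide, and transfer of the acetylide formed from 7 and Et2NH followed by reductive elimination gives ynone 9 (C4a–C4 and C4–C3 bonds). Et2NH then adds to the ynone to give enaminone 10, and the ortho phenoxide closes ring C by a 6-endo-trig oxa-Michael addition at C2 with loss of Et2NH (O1–C2 bond). The closest known reaction type is the palladium-catalysed carbonylative coupling of ortho-iodophenols with terminal alkynes in a secondary amine, which gives flavones. No stereocentre is formed; the existing one should survive because the medium is basic throughout and its C–H is not acidic. Three selectivities are needed. Carbonylation must precede alkyne coupling, which the CO pressure and the ready CO insertion of a di-ortho-substituted arylpalladium favour. Closure must be 6-endo and not 5-exo to the aurone, which the enaminone pathway secures. Closure must be at O1 and not at the C5 oxygen, which is secured because only the hydroxyl next to the side chain is free while the C5 oxygen is benzylated and the iodine fixes C4a; only the 8-substituted flavone can form.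

Step 5
Reactants: 11 5,7-bis(benzyloxy)-8-[(1R)-1-(4-benzyloxyphenyl)ethyl]-2-(4-methoxyphenyl)-4H-chromen-4-one
Product: 14 5,7-bis(benzyloxy)-8-[(1R)-1-(4-benzyloxyphenyl)ethyl]-3-hydroxy-2-(4-methoxyphenyl)-4H-chromen-4-one, via 3-lithioflavone 12 (not isolated), via boronate 13 (not isolated)
Conditions: LDA (1.3 equiv), THF, −78 °C; B(OMe)3, −78 → 0 °C; AcOH, 30% aq H2O2, 0 °C → rt
Reagents that add atoms: hydrogen peroxide, OO (the C3 oxygen); trimethyl borate, COB(OC)OC (boron and methoxy groups of intermediate 13 only)
Why: Deprotonative C3 lithiation of a flavone, borate trapping and oxidative C–B to C–O migration; C3–H is the only sp2 C–H next to the carbonyl and the lithium is held by the carbonyl oxygen, while LDA at −78 °C should be too weak and too hindered to touch the benzyl ethers or the diaryl methine. Oxidation under acidic peroxide avoids nucleophilic epoxidation of the pyranone.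

Step 6
Reactants: 14 5,7-bis(benzyloxy)-8-[(1R)-1-(4-benzyloxyphenyl)ethyl]-3-hydroxy-2-(4-methoxyphenyl)-4H-chromen-4-one
Product: 15 5,7-bis(benzyloxy)-8-[(1R)-1-(4-benzyloxyphenyl)ethyl]-3-methoxy-2-(4-methoxyphenyl)-4H-chromen-4-one
Conditions: MeI, K2CO3, acetone, reflux
Reagents that add atoms: iodomethane, CI
Why: Williamson O-methylation of the acidic flavonol hydroxyl, the only free hydroxyl in 14, so no regiochemical question arises; mild carbonate base does not affect the stereocentre.

Step 7
Reactants: 15 5,7-bis(benzyloxy)-8-[(1R)-1-(4-benzyloxyphenyl)ethyl]-3-methoxy-2-(4-methoxyphenyl)-4H-chromen-4-one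
Product: 16 5,7-dihydroxy-8-[(1R)-1-(4-hydroxyphenyl)ethyl]-3-methoxy-2-(4-methoxyphenyl)-4H-chromen-4-one
Conditions: H2 (1 atm), 10% Pd/C, EtOAc–MeOH, rt
Reagents that add atoms: none
Why: Catalytic hydrogenolysis of three aryl benzyl ethers; methyl ethers, the tetrasubstituted pyranone double bond and the benzylic C–C bonds are not cleaved under these conditions, and the neutral medium avoids acid-induced isomerisation of the free 5-hydroxy-8-alkyl flavone.

## Compound list

1 | 1-[2,4-bis(benzyloxy)-6-hydroxyphenyl]ethan-1-one | CC(=O)c1c(O)cc(OCc2ccccc2)cc1OCc1ccccc1 | starting material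
2 | [4-(benzyloxy)phenyl]magnesium bromide (solution in THF) | Br[Mg]c1ccc(OCc2ccccc2)cc1 | starting material
3 | 3,5-bis(benzyloxy)-2-{1-[4-(benzyloxy)phenyl]-1-hydroxyethyl}phenol (racemic) | CC(O)(c1ccc(OCc2ccccc2)cc1)c1c(O)cc(OCc2ccccc2)cc1OCc1ccccc1 | intermediate (not isolated)
4 | 3,5-bis(benzyloxy)-2-{1-[4-(benzyloxy)phenyl]ethenyl}phenol | C=C(c1ccc(OCc2ccccc2)cc1)c1c(O)cc(OCc2ccccc2)cc1OCc1ccccc1 | intermediate
5 | 3,5-bis(benzyloxy)-2-[(1R)-1-(4-benzyloxyphenyl)ethyl]phenol | Oc1cc(OCc2ccccc2)cc(OCc2ccccc2)c1[C@H](C)c1ccc(OCc2ccccc2)cc1 | intermediate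
6 | 3,5-bis(benzyloxy)-2-[(1R)-1-(4-benzyloxyphenyl)ethyl]-6-iodophenol | Oc1c(I)c(OCc2ccccc2)cc(OCc2ccccc2)c1[C@H](C)c1ccc(OCc2ccccc2)cc1 | intermediate
7 | 4-ethynylanisole (1-ethynyl-4-methoxybenzene) | C#Cc1ccc(OC)cc1 | starting material
8 | carbon monoxide | [C-]#[O+] | starting material
9 | 1-{4,6-bis(benzyloxy)-3-[(1R)-1-(4-benzyloxyphenyl)ethyl]-2-hydroxyphenyl}-3-(4-methoxyphenyl)prop-2-yn-1-one | COc1ccc(C#CC(=O)c2c(O)c([C@H](C)c3ccc(OCc4ccccc4)cc3)c(OCc3ccccc3)cc2OCc2ccccc2)cc1 | intermediate (not isolated)
10 | 1-{4,6-bis(benzyloxy)-3-[(1R)-1-(4-benzyloxyphenyl)ethyl]-2-hydroxyphenyl}-3-(diethylamino)-3-(4-methoxyphenyl)prop-2-en-1-one (alkene geometry not fixed) | CCN(CC)C(=CC(=O)c1c(O)c([C@H](C)c2ccc(OCc3ccccc3)cc2)c(OCc2ccccc2)cc1OCc1ccccc1)c1ccc(OC)cc1 | intermediate (not isolated)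
11 | 5,7-bis(benzyloxy)-8-[(1R)-1-(4-benzyloxyphenyl)ethyl]-2-(4-methoxyphenyl)-4H-chromen-4-one | COc1ccc(-c2cc(=O)c3c(OCc4ccccc4)cc(OCc4ccccc4)c([C@H](C)c4ccc(OCc5ccccc5)cc4)c3o2)cc1 | intermediate
12 | {5,7-bis(benzyloxy)-8-[(1R)-1-(4-benzyloxyphenyl)ethyl]-2-(4-methoxyphenyl)-4-oxo-4H-chromen-3-yl}lithium | COc1ccc(-c2oc3c([C@H](C)c4ccc(OCc5ccccc5)cc4)c(OCc4ccccc4)cc(OCc4ccccc4)c3c(=O)c2[Li])cc1 | intermediate (not isolated)
13 | dimethyl {5,7-bis(benzyloxy)-8-[(1R)-1-(4-benzyloxyphenyl)ethyl]-2-(4-methoxyphenyl)-4-oxo-4H-chromen-3-yl}boronate | COB(OC)c1c(-c2ccc(OC)cc2)oc2c([C@H](C)c3ccc(OCc4ccccc4)cc3)c(OCc3ccccc3)cc(OCc3ccccc3)c2c1=O | intermediate (not isolated)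
14 | 5,7-bis(benzyloxy)-8-[(1R)-1-(4-benzyloxyphenyl)ethyl]-3-hydroxy-2-(4-methoxyphenyl)-4H-chromen-4-one | COc1ccc(-c2oc3c([C@H](C)c4ccc(OCc5ccccc5)cc4)c(OCc4ccccc4)cc(OCc4ccccc4)c3c(=O)c2O)cc1 | intermediate
15 | 5,7-bis(benzyloxy)-8-[(1R)-1-(4-benzyloxyphenyl)ethyl]-3-methoxy-2-(4-methoxyphenyl)-4H-chromen-4-one | COc1ccc(-c2oc3c([C@H](C)c4ccc(OCc5ccccc5)cc4)c(OCc4ccccc4)cc(OCc4ccccc4)c3c(=O)c2OC)cc1 | intermediate
16 | 5,7-dihydroxy-8-[(1R)-1-(4-hydroxyphenyl)ethyl]-3-methoxy-2-(4-methoxyphenyl)-4H-chromen-4-one | COc1ccc(-c2oc3c([C@H](C)c4ccc(O)cc4)c(O)cc(O)c3c(=O)c2OC)cc1 | target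

## Step count and least certain steps

Total step count: 7. Longest linear sequence: 7 steps (1 → 4 → 5 → 6 → 11 → 14 → 15 → 16).

**Step 4 (key step).** The aroylpalladium intermediate may be intercepted by diethylamine (aminocarbonylation). The alkyne may couple before carbon monoxide is taken up, followed by closure to a benzofuran. Oxidative addition into the crowded, electron-rich C–I bond may be slow enough for the catalyst to decay. The fallback sets out from 6 and returns at 11 without any carbonylation. Stille coupling of 6 with tributyl(1-ethoxyvinyl)stannane (Pd(PPh3)4, toluene, 100 °C) gives 3,5-bis(benzyloxy)-2-[(1R)-1-(4-benzyloxyphenyl)ethyl]-6-(1-ethoxyethenyl)phenol F1. Brief stirring with dilute aqueous HCl at room temperature hydrolyses it to 1-{4,6-bis(benzyloxy)-3-[(1R)-1-(4-benzyloxyphenyl)ethyl]-2-hydroxyphenyl}ethan-1-one F2. Claisen–Schmidt condensation with 4-methoxybenzaldehyde (KOH, EtOH) gives (2E)-1-{4,6-bis(benzyloxy)-3-[(1R)-1-(4-benzyloxyphenyl)ethyl]-2-hydroxyphenyl}-3-(4-methoxyphenyl)prop-2-en-1-one F3. Oxidative cyclisation with catalytic I2 in DMSO at 120 °C closes ring C to 11. The acetyl group sits where the iodine was, so the regiochemistry is the same.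

**Step 3.** Iodination may go partly to C4 (para to the hydroxyl) or on to the di-iodide, because the preference for C6 is steric and not electronic. The fallback sets out from 5 and returns at 6. The phenol is protected (NaH, MOMCl, DMF, 0 °C) as 1,5-bis(benzyloxy)-2-[(1R)-1-(4-benzyloxyphenyl)ethyl]-3-(methoxymethoxy)benzene F4, the same compound as A11. Directed ortho-lithiation (n-BuLi, THF, −78 → −20 °C) at the position between the methoxymethoxy and benzyloxy groups and quenching with I2 give 1,5-bis(benzyloxy)-2-[(1R)-1-(4-benzyloxyphenyl)ethyl]-4-iodo-3-(methoxymethoxy)benzene F5. Short treatment with dilute HCl in MeOH–THF at room temperature removes the acetal and gives 6. The low temperature is meant to prevent benzylic lithiation of the benzyl ethers, and the brief, dilute acid to spare the benzylic centre.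

**Step 2.** Conversion may be slow or facial selectivity poor, because both positions ortho to the alkene on ring A are substituted, which twists the alkene and strains the rhodium chelate. The fallback sets out from 4 and returns at 5 by an organocatalytic transfer hydrogenation. A chiral BINOL-derived phosphoric acid (for example the 3,3'-bis(2,4,6-triisopropylphenyl) derivative, 5 mol%) and a Hantzsch ester in CH2Cl2 at room temperature are used. The acid tautomerises 4 to the ortho-quinone methide 3,5-bis(benzyloxy)-6-{1-[4-(benzyloxy)phenyl]ethylidene}cyclohexa-2,4-dien-1-one F6, held in a hydrogen-bonded chiral ion pair. Hydride from the Hantzsch ester then adds to the exocyclic carbon on the face left open by the catalyst.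

**Step 5.** Metalation may be incomplete, the 3-lithio species may add to unreacted flavone, or the oxidation may stop at the borate stage. The fallback sets out from 11 and returns at 14 by electrophilic oxidation. Dimethyldioxirane in acetone–CH2Cl2 (0 °C → rt) epoxidises the C2–C3 double bond to 4,6-bis(benzyloxy)-3-[(1R)-1-(4-benzyloxyphenyl)ethyl]-1a-(4-methoxyphenyl)-1a,7a-dihydro-7H-oxireno[2,3-b]chromen-7-one F7 (mixture of epoxide diastereomers). A trace of p-TsOH opens the epoxide with loss of the C3 proton to give 14.

**Step 1.** The basic Grignard reagent may enolise the methyl ketone, or addition to the crowded, electron-rich carbonyl may stall, so that 1 is returned. The fallback sets out from 1 and returns at 4 without a carbonyl addition. Condensation with 4-methylbenzenesulfonohydrazide (MeOH, 60 °C) gives N'-{1-[2,4-bis(benzyloxy)-6-hydroxyphenyl]ethylidene}-4-methylbenzenesulfonohydrazide F8. Palladium-catalysed tosylhydrazone–aryl halide coupling with 1-(benzyloxy)-4-bromobenzene (Pd2(dba)3, XPhos, LiOtBu in excess, dioxane, 100 °C) then proceeds through the diazo compound, a palladium carbene, aryl migration and β-hydride elimination from the methyl group to give 4.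

## Further compounds

F1 | step 4 | 3,5-bis(benzyloxy)-2-[(1R)-1-(4-benzyloxyphenyl)ethyl]-6-(1-ethoxyethenyl)phenol | CCOC(=C)c1c(O)c([C@H](C)c2ccc(OCc3ccccc3)cc2)c(OCc2ccccc2)cc1OCc1ccccc1
F2 | step 4 | 1-{4,6-bis(benzyloxy)-3-[(1R)-1-(4-benzyloxyphenyl)ethyl]-2-hydroxyphenyl}ethan-1-one | CC(=O)c1c(O)c([C@H](C)c2ccc(OCc3ccccc3)cc2)c(OCc2ccccc2)cc1OCc1ccccc1
F3 | step 4 | (2E)-1-{4,6-bis(benzyloxy)-3-[(1R)-1-(4-benzyloxyphenyl)ethyl]-2-hydroxyphenyl}-3-(4-methoxyphenyl)prop-2-en-1-one | COc1ccc(/C=C/C(=O)c2c(O)c([C@H](C)c3ccc(OCc4ccccc4)cc3)c(OCc3ccccc3)cc2OCc2ccccc2)cc1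
F4 | step 3 | 1,5-bis(benzyloxy)-2-[(1R)-1-(4-benzyloxyphenyl)ethyl]-3-(methoxymethoxy)benzene | COCOc1cc(OCc2ccccc2)cc(OCc2ccccc2)c1[C@H](C)c1ccc(OCc2ccccc2)cc1
F5 | step 3 | 1,5-bis(benzyloxy)-2-[(1R)-1-(4-benzyloxyphenyl)ethyl]-4-iodo-3-(methoxymethoxy)benzene | COCOc1c(I)c(OCc2ccccc2)cc(OCc2ccccc2)c1[C@H](C)c1ccc(OCc2ccccc2)cc1
F6 | step 2 | 3,5-bis(benzyloxy)-6-{1-[4-(benzyloxy)phenyl]ethylidene}cyclohexa-2,4-dien-1-one | CC(c1ccc(OCc2ccccc2)cc1)=C1C(=O)C=C(OCc2ccccc2)C=C1OCc1ccccc1
F7 | step 5 | 4,6-bis(benzyloxy)-3-[(1R)-1-(4-benzyloxyphenyl)ethyl]-1a-(4-methoxyphenyl)-1a,7a-dihydro-7H-oxireno[2,3-b]chromen-7-one | COc1ccc(C23OC2C(=O)c2c(OCc4ccccc4)cc(OCc4ccccc4)c([C@H](C)c4ccc(OCc5ccccc5)cc4)c2O3)cc1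
F8 | step 1 | N'-{1-[2,4-bis(benzyloxy)-6-hydroxyphenyl]ethylidene}-4-methylbenzenesulfonohydrazide | CC(=NNS(=O)(=O)c1ccc(C)cc1)c1c(O)cc(OCc2ccccc2)cc1OCc1ccccc1
A1 | alternative 1 | 3,5-bis(benzyloxy)-2-(trimethylsilyl)phenyl trifluoromethanesulfonate | C[Si](C)(C)c1c(OCc2ccccc2)cc(OCc2ccccc2)cc1OS(=O)(=O)C(F)(F)F
A2 | alternative 1 | 3,5-bis(benzyloxy)benzyne | C1#CC(OCc2ccccc2)=CC(OCc2ccccc2)=C1
A3 | alternative 1 | 1-[4-(benzyloxy)phenyl]ethan-1-one | CC(=O)c1ccc(OCc2ccccc2)cc1
A4 | alternative 1 | 3,5-bis(benzyloxy)-2-{1-[4-(benzyloxy)phenyl]ethenyl}phenol | C=C(c1ccc(OCc2ccccc2)cc1)c1c(O)cc(OCc2ccccc2)cc1OCc1ccccc1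
A5 | alternative 2 | 3-ethoxycyclobut-2-en-1-one | CCOC1=CC(=O)C1
A6 | alternative 2 | {[(3R)-3-(4-benzyloxyphenyl)but-1-yn-1-yl]oxy}tri(propan-2-yl)silane | CC(C)[Si](OC#C[C@H](C)c1ccc(OCc2ccccc2)cc1)(C(C)C)C(C)C
A7 | alternative 2 | 2-[(1R)-1-(4-benzyloxyphenyl)ethyl]-5-ethoxy-3-(triisopropylsilyloxy)phenol | CCOc1cc(O)c([C@H](C)c2ccc(OCc3ccccc3)cc2)c(O[Si](C(C)C)(C(C)C)C(C)C)c1
A8 | alternative 3 | 4-(benzyloxy)benzenediazonium tetrafluoroborate | N#[N+]c1ccc(OCc2ccccc2)cc1.F[B-](F)(F)F
A9 | alternative 3 | ethylene | C=C
A10 | alternative 3 | [2,4-bis(benzyloxy)-6-(methoxymethoxy)phenyl]boronic acid | OB(O)c1c(OCc2ccccc2)cc(OCc2ccccc2)cc1OCOC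
A11 | alternative 3 | 1,5-bis(benzyloxy)-2-[(1R)-1-(4-benzyloxyphenyl)ethyl]-3-(methoxymethoxy)benzene | COCOc1cc(OCc2ccccc2)cc(OCc2ccccc2)c1[C@H](C)c1ccc(OCc2ccccc2)cc1
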